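# Proposed synthesis of (2R,3R)-epicatechin 3-O-vanillate (25) by benzannulation of ring A

## Analysis of the target

Compound 25 is the O3 vanillate of a 2,3-cis flavan-3-ol. It is a chroman built from the phloroglucinol-type ring A and the dihydropyran ring C, with a 3,4-dihydroxyphenyl ring B on C2 and a 4-hydroxy-3-methoxybenzoyl group on the C3 oxygen. The only stereocenters are the adjacent C2 and C3, both R, which puts the aryl group and the acyloxy group cis on ring C, the less stable relative arrangement. C2 is a benzylic ether carbon next to an oxygen-rich ring B, so it ionises under acid and, once the para hydroxyl of ring B is free, epimerises under base by ring opening to a quinone methide. Five free phenols (an air-sensitive catechol and a strongly nucleophilic ring A among them) must coexist with an aryl ester at the end, so the phenols are best unmasked last and under neutral conditions. The synthesis is hard on three counts: the cis relation with absolute control, acylation of one secondary hydroxyl beside five phenolic oxygens, and attachment of C4 to the electron-rich ring A without loss of regiocontrol. The strategy rests on ring A: its oxygens sit on C5, C7 and C8a in a 1,3,5 pattern, and its single carbon substituent, C4, sits on C4a between C5 and C8a. A benzannulation of a 3-oxygenated vinylketene with a siloxyalkyne delivers exactly this pattern (hydroxyl, alkyl, silyloxy, then alkoxy para to the alkyl group), so ring A can be assembled around a chain that already holds C2, C3 and C4, with its three oxygens differentiated from the start.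

## Retrosynthetic reasoning

**Unmasking.** Target 25 is traced to 24, in which the four remaining phenols are benzyl ethers, and 24 to its C5 silyl ether 23. Hydrogenolysis is the last step because it is neutral and leaves the ester and the C2 ether alone. The silyl group comes off one step earlier so that the final product needs no chromatography from ammonium salts.

**C3–O acyl bond.** Cutting the ester of 23 gives chromanol 21 and the benzyl-protected acid 22. At this stage the C3 hydroxyl is the only free hydroxyl, because the C5 oxygen is still silylated. This is the reason for keeping the silyl ether through the ring closure.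

**O1–C2 bond.** Ring C of 21 is opened at O1–C2, not at C4–C4a, because a phenol oxygen can displace an activated benzylic hydroxyl in a 6-exo closure under neutral Mitsunobu conditions. This leads to triol 19, whose benzylic carbon has the opposite (S) configuration, since the closure inverts it; C3 is untouched. The erythro (1S,2R) diol therefore maps onto the cis (2R,3R) chroman. Triol 19 comes from acetonide 18. Either oxygen flanking C4a would give the same chroman on closure, so no regiochemical question arises here.

**Ring A (the strategic cut).** Phenol 18 is cut at C4a–C8a, C5–C6 and C8–C8a into siloxyalkyne 11 and cyclobutenone 13. The two alkyne carbons become C4a and C5, and the four ring carbons of 13 become C8a, C6, C7 and C8. The cut is made here because it removes the whole aromatic ring in one step and leaves a chain in which both stereocenters are already in place and masked as an acetonide. The forward reaction must join the chain-bearing alkyne carbon to the ketene carbonyl carbon, so that the chain ends up between the new hydroxyl and the silyloxy group. Both chain hydroxyls must be masked, because ketenes acylate alcohols.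

**Cyclobutenone.** Compound 13 is traced to the ethyl analogue 12 by exchange of the enol ether alkyl group. A benzyl group is needed because the C7 oxygen must be freed by hydrogenolysis at the end.

**Siloxyalkyne.** The C–O bond of the ynol ether in 11 is cut back to terminal alkyne 8 through its acetylide 9 and ynolate 10. Alkyne 8 comes from the C-silylated acetonide 7, and 7 from diol 6.

**C4–C4a bond.** Diol 6 is cut between the propargylic CH2 and the alkyne into epoxy alcohol 4 and silylacetylene 5. Opening a terminal epoxide with an acetylide is unambiguous in its regiochemistry and does not touch either stereocenter.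

**Stereocenters.** Epoxy alcohol 4 is traced to racemic allylic alcohol 3 by a Sharpless kinetic resolution. This one operation selects the carbinol configuration and sets the oxirane carbon, giving the erythro relation needed for the later inversion. Alcohol 3 comes from aldehyde 1 and vinyl Grignard reagent 2, which forms the C2–C3 bond.

## Alternatives that were turned down

**Alternative 1:** Ring C is cut at C3–C4 and O1–C2 together.

- *Forward key step.* A chiral phosphoric acid dehydrates salicyl alcohol A2 to the ortho-quinone methide A4. A4 adds the Z-configured enol ester A3 in a hetero-Diels–Alder reaction and gives A1, the fully benzylated target.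
- *For.* Nothing is more convergent. A3 already carries ring B and the vanillate. Both stereocenters, ring C and the ester arrive in one step, and A1 is one hydrogenolysis from 25. The route would be about a third as long as the chosen one.
- *Against.* Three selectivities depend on one step with no proven handle.
  - Orientation: A3 must react as a styrene, with C3 as the nucleophilic carbon and charge building at benzylic C2. This runs against the polarisation from its enol ester oxygen, so the dienophile is sluggish and the orientation is not secure.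
  - Cis relation: it survives only if the Z geometry is transferred in a concerted addition. A stepwise path through a benzylic cation stabilised by ring B allows rotation toward the trans product.
  - Enantiocontrol: A3 offers the acid catalyst no hydrogen-bond donor for two-point binding.
- *Comparison.* Alternative 1 is clearly stronger on step economy. The chosen strategy instead sets both stereocenters by a reagent-controlled reaction on an open chain before any ring exists. Its key step creates no stereocenter, so it can fail in reactivity but not in selectivity.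

**Alternative 2:** Ring C is cut at O1–C8a and C4–C4a (aryne addition) and at O1–C2 (electrocyclisation).

- *Forward key step.* A fluoride source releases aryne A8 from silyl triflate A6. A8 adds the carbonyl group of enal A7 in a (2+2) manner, the four-membered adduct opens to an ortho-quinone methide, and oxa-6π closure gives the racemic chromene A5.
- *For.* Ring C forms from two simple partners. The alkoxy group next to the aryne bond directs the carbonyl oxygen to the remote aryne carbon, which is the orientation the target needs. Ring A needs no differentiation of its oxygens.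
- *Against.* A5 carries neither stereocenter in usable form. C2 is made in an uncatalysed pericyclic closure and is racemic, and C3 has no oxygen. Hydration of the C3=C4 bond anti to the aryl group would give the trans alcohol, so a resolution and an oxidation–reduction inversion at C3 would both have to follow. A6 itself needs several steps.
- *Comparison.* It reaches the bare skeleton in as few or fewer steps. It then discards half the material late in the sequence and spends further steps correcting C3. The chosen route also discards half in its kinetic resolution, but at the second step and on cheap material, and the stereocenters need no later correction.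

**Alternative 3:** Ring C is cut at C4–C4a.

- *Forward key step.* In epoxy ether A10 the O1–C2 bond already exists. A Lewis acid or a strongly hydrogen-bond-donating fluorinated alcohol solvent activates the epoxide, and the ring A carbon ortho to the ether oxygen attacks the epoxide CH2 to give chromanol A9.
- *For.* It is the shortest of all. A10 should be available from compound 4 and phenol A11 by a Mitsunobu etherification with inversion. A9 needs only acylation with 22 and hydrogenolysis, about half the steps of the chosen route. The two ortho positions of the symmetric ring are equivalent and doubly activated, and no phenol has to be differentiated.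
- *Against.* The closure must attack the primary terminus (6-endo). An activated epoxide prefers to open at its more substituted carbon, and 5-exo attack there gives a dihydrobenzofuran. The benzylic C2–O bond of A10 has a para-alkoxy ring B on one side and a phenoxide leaving group on the other. It is the most acid-labile bond in the molecule, and ionisation under the activating conditions would scramble C2 or detach ring A.
- *Comparison.* Alternative 3 is stronger on step count and, if the regiochemistry held, would be the most economical. The chosen strategy never exposes a benzylic aryl ether to acid and forms C4–C4a as an acetylide–epoxide bond whose regiochemistry is not in doubt. It pays with roughly twice the number of steps and a key step that carries the risk.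

Key step: step 8

## Route

Remark: the titanium–tartrate epoxidation is assumed to follow its usual rule for secondary allylic alcohols, under which the L-(+)-tartrate consumes the (R)-enantiomer of 3 and gives the erythro epoxy alcohol 4.

Remark: compounds 12 and 22 are taken to be purchasable.

In the names below, "Diox-CH2" stands for the group [(4R,5S)-5-[3,4-bis(benzyloxy)phenyl]-2,2-dimethyl-1,3-dioxolan-4-yl]methyl.

Step 1
Reactants: 1 3,4-bis(benzyloxy)benzaldehyde; 2 vinylmagnesium bromide
Product: 3 rac-1-[3,4-bis(benzyloxy)phenyl]prop-2-en-1-ol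
Conditions: CH2=CHMgBr, THF, 0 °C; aq NH4Cl
Reagents that add atoms: none
Why: Grignard 1,2-addition to an aryl aldehyde with no competing electrophile; the carbinol is formed racemic and is resolved in step 2.

Step 2
Reactants: 3 rac-1-[3,4-bis(benzyloxy)phenyl]prop-2-en-1-ol
Product: 4 (S)-[3,4-bis(benzyloxy)phenyl][(2R)-oxiran-2-yl]methanol (erythro epoxy alcohol)
Conditions: Ti(OiPr)4 (10 mol %), L-(+)-diisopropyl tartrate (12 mol %), t-BuOOH (0.45 equiv), 4 Å MS, CH2Cl2, −20 °C
Reagents that add atoms: tert-butyl hydroperoxide, CC(C)(C)OO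
Why: Sharpless kinetic resolution of a secondary allylic alcohol: the tartrate catalyst should epoxidise the (R)-enantiomer of 3 much faster than the (S)-enantiomer, and on the alkene face that gives the erythro product. The oxirane carbon (R) is thus set by the catalyst and the carbinol (S in 4 by the change of substituent ranking) is selected by the resolution; conversion is held below half and the unreacted (S)-3 is separated.

Step 3
Reactants: 4 (S)-[3,4-bis(benzyloxy)phenyl][(2R)-oxiran-2-yl]methanol; 5 ethynyltrimethylsilane
Product: 6 (1S,2R)-1-[3,4-bis(benzyloxy)phenyl]-5-(trimethylsilyl)pent-4-yne-1,2-diol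
Conditions: 5 (3 equiv), n-BuLi, THF, −78 °C; BF3·OEt2, then 4, −78 °C; aq NaHCO3
Reagents that add atoms: none
Why: Yamaguchi-type BF3-promoted alkynylation: the lithium acetylide opens the terminal epoxide by SN2 attack at the CH2 carbon, so neither stereocenter is touched. The excess acetylide takes up the hydroxyl proton.

Step 4
Reactants: 6 (1S,2R)-1-[3,4-bis(benzyloxy)phenyl]-5-(trimethylsilyl)pent-4-yne-1,2-diol
Product: 7 (4S,5R)-4-[3,4-bis(benzyloxy)phenyl]-2,2-dimethyl-5-[3-(trimethylsilyl)prop-2-yn-1-yl]-1,3-dioxolane (cis acetonide)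
Conditions: Me2C(OMe)2, PPTS (cat.), CH2Cl2, rt
Reagents that add atoms: 2,2-dimethoxypropane, COC(C)(C)OC
Why: Acid-catalysed acetal exchange closes the five-membered acetonide on the 1,2-diol; the erythro diol gives the cis-dioxolane without change at either carbon.

Step 5
Reactants: 7 (4S,5R)-4-[3,4-bis(benzyloxy)phenyl]-2,2-dimethyl-5-[3-(trimethylsilyl)prop-2-yn-1-yl]-1,3-dioxolane
Product: 8 (4S,5R)-4-[3,4-bis(benzyloxy)phenyl]-2,2-dimethyl-5-(prop-2-yn-1-yl)-1,3-dioxolane
Conditions: K2CO3, MeOH, rt
Reagents that add atoms: none
Why: Methanolysis of the alkynyl C–Si bond under mild base; the acetonide and benzyl ethers are inert.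

Step 6
Reactants: 8 (4S,5R)-4-[3,4-bis(benzyloxy)phenyl]-2,2-dimethyl-5-(prop-2-yn-1-yl)-1,3-dioxolane
Product: 11 (4S,5R)-4-[3,4-bis(benzyloxy)phenyl]-2,2-dimethyl-5-{3-[tri(propan-2-yl)silyloxy]prop-2-yn-1-yl}-1,3-dioxolane, via lithium acetylide 9 (not isolated), via lithium ynolate 10 (not isolated)
Conditions: n-BuLi, THF, −78 °C; t-BuOOLi (from t-BuOOH, LiN(SiMe3)2), −78 → 0 °C; i-Pr3SiOTf, −78 → 0 °C
Reagents that add atoms: lithium tert-butyl peroxide, CC(C)(C)OO[Li]; triisopropylsilyl trifluoromethanesulfonate, CC(C)[Si](C(C)C)(C(C)C)OS(=O)(=O)C(F)(F)F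
Why: Oxidation of a lithium acetylide by a lithium alkyl peroxide (oxygen transfer with loss of tert-butoxide) gives the ynolate, and the bulky silyl triflate should silylate it on oxygen at low temperature to give the siloxyalkyne. The stereocenters are remote and the acetonide tolerates the base.

Step 7
Reactants: 12 3-ethoxycyclobut-2-en-1-one
Product: 13 3-(benzyloxy)cyclobut-2-en-1-one
Conditions: BnOH, CSA (cat.), toluene, 50 °C, 5 Å MS
Reagents that add atoms: benzyl alcohol, OCc1ccccc1
Why: Acid-catalysed exchange of a vinylogous ester (addition of the alcohol at C3, loss of ethanol), as known for alkoxy enones and squaric esters; removal of ethanol drives it.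

Step 8
Reactants: 11 (4S,5R)-4-[3,4-bis(benzyloxy)phenyl]-2,2-dimethyl-5-{3-[tri(propan-2-yl)silyloxy]prop-2-yn-1-yl}-1,3-dioxolane; 13 3-(benzyloxy)cyclobut-2-en-1-one
Product: 18 5-(benzyloxy)-2-(Diox-CH2)-3-{[tri(propan-2-yl)silyl]oxy}phenol, via vinylketene 14 (not isolated), via vinylcyclobutenone 15 (not isolated), via dienylketene 16 (not isolated), via cyclohexadienone 17 (not isolated)
Conditions: 13 (1.2 equiv), toluene, 80 → 110 °C, sealed tube
Reagents that add atoms: none
Why: On heating, 13 should open by 4π electrocyclic ring opening to vinylketene 14, which adds the siloxyalkyne 11 across its ketene C=C bond in a (2+2) cycloaddition to give 15 (C4a–C8a and C5–C6 formed). Cyclobutenone 15 opens (4π) to dienylketene 16; the isomer with the ketene carbon and the alkoxyvinyl group cis closes ring A by a thermal disrotatory 6π electrocyclisation (C8–C8a formed) to cyclohexadienone 17, which tautomerises to phenol 18, while the isomer that cannot close reverts to 15. The closest known reaction is the Danheiser benzannulation of cyclobutenones with siloxyalkynes to resorcinol monosilyl ethers; here the 3-alkoxy group of the cyclobutenone supplies the third oxygen. No stereocenter is created: the C4 center of 15 is erased on ring opening, and C2 and C3 of the future flavan are locked in the acetonide one CH2 away from the reacting carbons. The selectivity needed is the orientation of the (2+2) step: the alkyne carbon remote from the siloxy oxygen, which carries the chain and is the nucleophilic one, must bond to the ketene carbonyl carbon, and the oxygen polarisation of the ynol ether secures this. The chain therefore lies between the free hydroxyl (C8a) and the silyloxy group (C5), with the benzyloxy group para to it (C7). The acetonide removes every hydroxyl that could capture a ketene.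

Step 9
Reactants: 18 5-(benzyloxy)-2-(Diox-CH2)-3-{[tri(propan-2-yl)silyl]oxy}phenol
Product: 19 (1S,2R)-3-[4-(benzyloxy)-2-hydroxy-6-{[tri(propan-2-yl)silyl]oxy}phenyl]-1-[3,4-bis(benzyloxy)phenyl]propane-1,2-diol
Conditions: AcOH/H2O/THF (3:1:1), 40 °C
Reagents that add atoms: none
Why: Acetal hydrolysis proceeds by cleavage at the acetal carbon (tertiary oxocarbenium ion), not at the benzylic C–O bond, so both carbinol configurations should be kept; the aryl silyl ether and benzyl ethers are stable to aqueous acetic acid.

Step 10
Reactants: 19 (1S,2R)-3-[4-(benzyloxy)-2-hydroxy-6-{[tri(propan-2-yl)silyl]oxy}phenyl]-1-[3,4-bis(benzyloxy)phenyl]propane-1,2-diol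
Product: 21 (2R,3R)-7-(benzyloxy)-2-[3,4-bis(benzyloxy)phenyl]-5-{[tri(propan-2-yl)silyl]oxy}-3,4-dihydro-2H-chromen-3-ol, via benzylic oxyphosphonium phenoxide 20 (not isolated)
Conditions: PPh3, DIAD, THF, 0 °C → rt
Reagents that add atoms: none
Why: Intramolecular Mitsunobu etherification, known for 1,3-diarylpropane-1,2-diols with an ortho phenol: the phenol is the only acidic partner and displaces the activated benzylic oxygen of 20 in a 6-exo-tet SN2 closure. Inversion turns the (S) benzylic carbinol into (R)-C2, cis to the untouched (R)-C3 hydroxyl.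

Step 11
Reactants: 21 (2R,3R)-7-(benzyloxy)-2-[3,4-bis(benzyloxy)phenyl]-5-{[tri(propan-2-yl)silyl]oxy}-3,4-dihydro-2H-chromen-3-ol; 22 4-(benzyloxy)-3-methoxybenzoic acid
Product: 23 (2R,3R)-7-(benzyloxy)-2-[3,4-bis(benzyloxy)phenyl]-5-{[tri(propan-2-yl)silyl]oxy}-3,4-dihydro-2H-chromen-3-yl 4-(benzyloxy)-3-methoxybenzoate
Conditions: EDC·HCl, DMAP, CH2Cl2, rt
Reagents that add atoms: none
Why: Steglich-type carbodiimide esterification with DMAP as acyl-transfer catalyst; the C3 hydroxyl is the only free hydroxyl, and acylation at oxygen does not touch C3 itself.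

Step 12
Reactants: 23 (2R,3R)-7-(benzyloxy)-2-[3,4-bis(benzyloxy)phenyl]-5-{[tri(propan-2-yl)silyl]oxy}-3,4-dihydro-2H-chromen-3-yl 4-(benzyloxy)-3-methoxybenzoate
Product: 24 (2R,3R)-7-(benzyloxy)-2-[3,4-bis(benzyloxy)phenyl]-5-hydroxy-3,4-dihydro-2H-chromen-3-yl 4-(benzyloxy)-3-methoxybenzoate
Conditions: Bu4NF, AcOH, THF, 0 °C
Reagents that add atoms: none
Why: Fluoride cleavage of an aryl silyl ether; the acetic acid buffer protonates the phenoxide as it forms, so the ester is not attacked.

Step 13
Reactants: 24 (2R,3R)-7-(benzyloxy)-2-[3,4-bis(benzyloxy)phenyl]-5-hydroxy-3,4-dihydro-2H-chromen-3-yl 4-(benzyloxy)-3-methoxybenzoate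
Product: 25 (2R,3R)-2-(3,4-dihydroxyphenyl)-5,7-dihydroxy-3,4-dihydro-2H-chromen-3-yl 4-hydroxy-3-methoxybenzoate
Conditions: H2 (1 atm), Pd(OH)2/C, THF/MeOH, rt
Reagents that add atoms: none
Why: Catalytic hydrogenolysis removes the four benzyl ethers under neutral conditions; the ester, the cyclic C2–O1 ether and both stereocenters should be unaffected, and the product needs only filtration.

## Compound list

1 | 3,4-bis(benzyloxy)benzaldehyde | O=Cc1ccc(OCc2ccccc2)c(OCc2ccccc2)c1 | starting material
2 | vinylmagnesium bromide | C=C[Mg]Br | starting material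
3 | rac-1-[3,4-bis(benzyloxy)phenyl]prop-2-en-1-ol | C=CC(O)c1ccc(OCc2ccccc2)c(OCc2ccccc2)c1 | intermediate
4 | (S)-[3,4-bis(benzyloxy)phenyl][(2R)-oxiran-2-yl]methanol | O[C@@H](c1ccc(OCc2ccccc2)c(OCc2ccccc2)c1)[C@H]1CO1 | intermediate
5 | ethynyltrimethylsilane | C#C[Si](C)(C)C | starting material
6 | (1S,2R)-1-[3,4-bis(benzyloxy)phenyl]-5-(trimethylsilyl)pent-4-yne-1,2-diol | C[Si](C)(C)C#CC[C@@H](O)[C@@H](O)c1ccc(OCc2ccccc2)c(OCc2ccccc2)c1 | intermediate
7 | (4S,5R)-4-[3,4-bis(benzyloxy)phenyl]-2,2-dimethyl-5-[3-(trimethylsilyl)prop-2-yn-1-yl]-1,3-dioxolane | C[Si](C)(C)C#CC[C@H]1OC(C)(C)O[C@H]1c1ccc(OCc2ccccc2)c(OCc2ccccc2)c1 | intermediate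
8 | (4S,5R)-4-[3,4-bis(benzyloxy)phenyl]-2,2-dimethyl-5-(prop-2-yn-1-yl)-1,3-dioxolane | C#CC[C@H]1OC(C)(C)O[C@H]1c1ccc(OCc2ccccc2)c(OCc2ccccc2)c1 | intermediate
9 | lithium acetylide of 8 (not isolated) | [Li]C#CC[C@H]1OC(C)(C)O[C@H]1c1ccc(OCc2ccccc2)c(OCc2ccccc2)c1 | intermediate
10 | lithium ynolate from 9 (not isolated) | [Li]OC#CC[C@H]1OC(C)(C)O[C@H]1c1ccc(OCc2ccccc2)c(OCc2ccccc2)c1 | intermediate
11 | (4S,5R)-4-[3,4-bis(benzyloxy)phenyl]-2,2-dimethyl-5-{3-[tri(propan-2-yl)silyloxy]prop-2-yn-1-yl}-1,3-dioxolane | CC(C)[Si](C(C)C)(C(C)C)OC#CC[C@H]1OC(C)(C)O[C@H]1c1ccc(OCc2ccccc2)c(OCc2ccccc2)c1 | intermediate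
12 | 3-ethoxycyclobut-2-en-1-one | CCOC1=CC(=O)C1 | starting material
13 | 3-(benzyloxy)cyclobut-2-en-1-one | O=C1C=C(OCc2ccccc2)C1 | intermediate
14 | 3-(benzyloxy)buta-1,3-dien-1-one, the vinylketene (not isolated) | C=C(OCc1ccccc1)C=C=O | intermediate
15 | 4-[1-(benzyloxy)ethenyl]-2-(Diox-CH2)-3-{[tri(propan-2-yl)silyl]oxy}cyclobut-2-en-1-one, both C4 epimers (not isolated) | O=C1C(C[C@H]2OC(C)(C)O[C@H]2c2ccc(OCc3ccccc3)c(OCc3ccccc3)c2)=C(O[Si](C(C)C)(C(C)C)C(C)C)C1C(=C)OCc1ccccc1 | intermediate
16 | 5-(benzyloxy)-2-(Diox-CH2)-3-{[tri(propan-2-yl)silyl]oxy}hexa-1,3,5-trien-1-one with C2 and C5 cis across C3=C4, the dienylketene (not isolated) | O=C=C(C[C@H]1OC(C)(C)O[C@H]1c1ccc(OCc2ccccc2)c(OCc2ccccc2)c1)/C(O[Si](C(C)C)(C(C)C)C(C)C)=C\C(=C)OCc1ccccc1 | intermediate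
17 | 5-(benzyloxy)-2-(Diox-CH2)-3-{[tri(propan-2-yl)silyl]oxy}cyclohexa-2,4-dien-1-one (not isolated) | O=C1CC(OCc2ccccc2)=CC(O[Si](C(C)C)(C(C)C)C(C)C)=C1C[C@H]1OC(C)(C)O[C@H]1c1ccc(OCc2ccccc2)c(OCc2ccccc2)c1 | intermediate
18 | 5-(benzyloxy)-2-(Diox-CH2)-3-{[tri(propan-2-yl)silyl]oxy}phenol | Oc1cc(OCc2ccccc2)cc(O[Si](C(C)C)(C(C)C)C(C)C)c1C[C@H]1OC(C)(C)O[C@H]1c1ccc(OCc2ccccc2)c(OCc2ccccc2)c1 | intermediate
19 | (1S,2R)-3-[4-(benzyloxy)-2-hydroxy-6-{[tri(propan-2-yl)silyl]oxy}phenyl]-1-[3,4-bis(benzyloxy)phenyl]propane-1,2-diol | Oc1cc(OCc2ccccc2)cc(O[Si](C(C)C)(C(C)C)C(C)C)c1C[C@@H](O)[C@@H](O)c1ccc(OCc2ccccc2)c(OCc2ccccc2)c1 | intermediate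
20 | benzylic O-triphenylphosphonium phenoxide of 19 (not isolated) | [O-]c1cc(OCc2ccccc2)cc(O[Si](C(C)C)(C(C)C)C(C)C)c1C[C@@H](O)[C@@H](O[P+](c1ccccc1)(c1ccccc1)c1ccccc1)c1ccc(OCc2ccccc2)c(OCc2ccccc2)c1 | intermediate
21 | (2R,3R)-7-(benzyloxy)-2-[3,4-bis(benzyloxy)phenyl]-5-{[tri(propan-2-yl)silyl]oxy}-3,4-dihydro-2H-chromen-3-ol | O[C@@H]1Cc2c(O[Si](C(C)C)(C(C)C)C(C)C)cc(OCc3ccccc3)cc2O[C@@H]1c1ccc(OCc2ccccc2)c(OCc2ccccc2)c1 | intermediate
22 | 4-(benzyloxy)-3-methoxybenzoic acid | COc1cc(C(=O)O)ccc1OCc1ccccc1 | starting material
23 | (2R,3R)-7-(benzyloxy)-2-[3,4-bis(benzyloxy)phenyl]-5-{[tri(propan-2-yl)silyl]oxy}-3,4-dihydro-2H-chromen-3-yl 4-(benzyloxy)-3-methoxybenzoate | COc1cc(C(=O)O[C@@H]2Cc3c(O[Si](C(C)C)(C(C)C)C(C)C)cc(OCc4ccccc4)cc3O[C@@H]2c2ccc(OCc3ccccc3)c(OCc3ccccc3)c2)ccc1OCc1ccccc1 | intermediate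
24 | (2R,3R)-7-(benzyloxy)-2-[3,4-bis(benzyloxy)phenyl]-5-hydroxy-3,4-dihydro-2H-chromen-3-yl 4-(benzyloxy)-3-methoxybenzoate | COc1cc(C(=O)O[C@@H]2Cc3c(O)cc(OCc4ccccc4)cc3O[C@@H]2c2ccc(OCc3ccccc3)c(OCc3ccccc3)c2)ccc1OCc1ccccc1 | intermediate
25 | (2R,3R)-2-(3,4-dihydroxyphenyl)-5,7-dihydroxy-3,4-dihydro-2H-chromen-3-yl 4-hydroxy-3-methoxybenzoate | COc1cc(C(=O)O[C@@H]2Cc3c(O)cc(O)cc3O[C@@H]2c2ccc(O)c(O)c2)ccc1O | target

## Step count and least certain steps

Total step count: 13. Longest linear sequence: 12 (steps 1 to 6, then 8 to 13); step 7 is a one-step side branch.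

**Step 8 (key step).** The 3-alkoxy group makes 13 a vinylogous ester, and this should raise the barrier to its electrocyclic opening. At the temperature then needed, the siloxyalkyne may be lost by silyl migration from oxygen to carbon, ketene 14 may dimerise, or excess 14 may acylate the product phenol.

The fallback makes the same vinylketene without heat. It sets out from 11 and comes back at 18.
- Base-catalysed addition of benzyl alcohol to ethyl but-2-ynoate (NaH cat., THF) gives ethyl (E)-3-(benzyloxy)but-2-enoate F1.
- LiOH in aqueous THF gives (E)-3-(benzyloxy)but-2-enoic acid F2.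
- Oxalyl chloride with catalytic DMF gives (E)-3-(benzyloxy)but-2-enoyl chloride F3.
- Slow addition of F3 to 11 and Et3N in toluene at room temperature should release 14 by 1,4-dehydrochlorination, which 11 traps as 15. Warming to 80 °C, enough for a 4-vinylcyclobutenone, then carries 15 through 16 and 17 to 18.

**Step 10.** The benzylic oxyphosphonium of 20 sits next to a para-alkoxy ring B and may ionise before the phenoxide displaces it. This would erode the inversion and give some of the 2,3-trans diastereomer. Activation of the other carbinol (dihydrobenzofuran or epoxide formation) is a second possible leak. C3 is never touched, so any trans material is a separable diastereomer and does not lower the enantiomeric purity of 21.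

The fallback ties both carbinols into one ring before the closure. It sets out from 19 and comes back at 21.
- Triethyl orthoformate and PPTS in 1,2-dichloroethane at 60 °C convert the diol into the cyclic orthoformate F4.
- F4 loses ethanol to a dioxolanylium ion, which the phenol opens at the benzylic carbon with inversion, giving (2R,3R)-7-(benzyloxy)-2-[3,4-bis(benzyloxy)phenyl]-5-{[tri(propan-2-yl)silyl]oxy}-3,4-dihydro-2H-chromen-3-yl formate F5.
- KHCO3 in methanol removes the formyl group to give 21.

**Step 7.** Under acid, the alcohol may add to the strained ring carbonyl and cleave the four-membered ring to acetoacetate-type esters, or traces of water may hydrolyse the enol ether.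

The fallback separates hydrolysis from alkylation. It sets out from 12 and comes back at 13.
- Dilute aqueous HCl hydrolyses 12 to cyclobutane-1,3-dione F6.
- Mitsunobu O-alkylation of this strongly acidic enol with benzyl alcohol (PPh3, DIAD, THF, 0 °C) gives 13 under neutral conditions.

**Step 3.** The free hydroxyl is the weak point. Its BF3-complexed benzylic alkoxide may ionise, or the alkoxide may migrate the epoxide (Payne-type) before the acetylide attacks, so that material is lost or the opening is less clean.

The fallback masks the hydroxyl. It sets out from 4 and comes back at 8.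
- TBSCl and imidazole in DMF give (2R)-2-{(S)-[3,4-bis(benzyloxy)phenyl][(tert-butyldimethylsilyl)oxy]methyl}oxirane F7.
- The same acetylide and BF3·OEt2 open F7 to (1S,2R)-1-[3,4-bis(benzyloxy)phenyl]-1-[(tert-butyldimethylsilyl)oxy]-5-(trimethylsilyl)pent-4-yn-2-ol F8.
- Bu4NF removes both silyl groups to give (1S,2R)-1-[3,4-bis(benzyloxy)phenyl]pent-4-yne-1,2-diol F9.
- 2,2-Dimethoxypropane with PPTS closes the acetonide to 8.

## Further compounds

F1 | step 8 | ethyl (E)-3-(benzyloxy)but-2-enoate | CCOC(=O)/C=C(\C)OCc1ccccc1
F2 | step 8 | (E)-3-(benzyloxy)but-2-enoic acid | OC(=O)/C=C(\C)OCc1ccccc1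
F3 | step 8 | (E)-3-(benzyloxy)but-2-enoyl chloride | ClC(=O)/C=C(\C)OCc1ccccc1
F4 | step 10 | 5-(benzyloxy)-2-{[(4R,5S)-5-[3,4-bis(benzyloxy)phenyl]-2-ethoxy-1,3-dioxolan-4-yl]methyl}-3-{[tri(propan-2-yl)silyl]oxy}phenol, both epimers at the orthoester carbon | Oc1cc(OCc2ccccc2)cc(O[Si](C(C)C)(C(C)C)C(C)C)c1C[C@H]1OC(OCC)O[C@H]1c1ccc(OCc2ccccc2)c(OCc2ccccc2)c1
F5 | step 10 | (2R,3R)-7-(benzyloxy)-2-[3,4-bis(benzyloxy)phenyl]-5-{[tri(propan-2-yl)silyl]oxy}-3,4-dihydro-2H-chromen-3-yl formate | O=CO[C@@H]1Cc2c(O[Si](C(C)C)(C(C)C)C(C)C)cc(OCc3ccccc3)cc2O[C@@H]1c1ccc(OCc2ccccc2)c(OCc2ccccc2)c1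
F6 | step 7 | cyclobutane-1,3-dione | O=C1CC(=O)C1
F7 | step 3 | (2R)-2-{(S)-[3,4-bis(benzyloxy)phenyl][(tert-butyldimethylsilyl)oxy]methyl}oxirane | CC(C)(C)[Si](C)(C)O[C@@H](c1ccc(OCc2ccccc2)c(OCc2ccccc2)c1)[C@H]1CO1
F8 | step 3 | (1S,2R)-1-[3,4-bis(benzyloxy)phenyl]-1-[(tert-butyldimethylsilyl)oxy]-5-(trimethylsilyl)pent-4-yn-2-ol | C[Si](C)(C)C#CC[C@@H](O)[C@@H](O[Si](C)(C)C(C)(C)C)c1ccc(OCc2ccccc2)c(OCc2ccccc2)c1
F9 | step 3 | (1S,2R)-1-[3,4-bis(benzyloxy)phenyl]pent-4-yne-1,2-diol | C#CC[C@@H](O)[C@@H](O)c1ccc(OCc2ccccc2)c(OCc2ccccc2)c1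
A1 | alternative 1 | (2R,3R)-5,7-bis(benzyloxy)-2-[3,4-bis(benzyloxy)phenyl]-3,4-dihydro-2H-chromen-3-yl 4-(benzyloxy)-3-methoxybenzoate | COc1cc(C(=O)O[C@@H]2Cc3c(OCc4ccccc4)cc(OCc4ccccc4)cc3O[C@@H]2c2ccc(OCc3ccccc3)c(OCc3ccccc3)c2)ccc1OCc1ccccc1
A2 | alternative 1 | 3,5-bis(benzyloxy)-2-(hydroxymethyl)phenol | OCc1c(O)cc(OCc2ccccc2)cc1OCc1ccccc1
A3 | alternative 1 | (Z)-2-[3,4-bis(benzyloxy)phenyl]ethenyl 4-(benzyloxy)-3-methoxybenzoate | COc1cc(C(=O)O/C=C\c2ccc(OCc3ccccc3)c(OCc3ccccc3)c2)ccc1OCc1ccccc1
A4 | alternative 1 | 3,5-bis(benzyloxy)-6-methylidenecyclohexa-2,4-dien-1-one | C=C1C(=O)C=C(OCc2ccccc2)C=C1OCc1ccccc1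
A5 | alternative 2 | rac-5,7-bis(benzyloxy)-2-[3,4-bis(benzyloxy)phenyl]-2H-chromene | C1=Cc2c(OCc3ccccc3)cc(OCc3ccccc3)cc2OC1c1ccc(OCc2ccccc2)c(OCc2ccccc2)c1
A6 | alternative 2 | 3,5-bis(benzyloxy)-2-(trimethylsilyl)phenyl trifluoromethanesulfonate | C[Si](C)(C)c1c(OS(=O)(=O)C(F)(F)F)cc(OCc2ccccc2)cc1OCc1ccccc1
A7 | alternative 2 | (E)-3-[3,4-bis(benzyloxy)phenyl]prop-2-enal | O=C/C=C/c1ccc(OCc2ccccc2)c(OCc2ccccc2)c1
A8 | alternative 2 | 3,5-bis(benzyloxy)benzyne | C1#CC(OCc2ccccc2)=CC(OCc2ccccc2)=C1
A9 | alternative 3 | (2R,3R)-5,7-bis(benzyloxy)-2-[3,4-bis(benzyloxy)phenyl]-3,4-dihydro-2H-chromen-3-ol | O[C@@H]1Cc2c(OCc3ccccc3)cc(OCc3ccccc3)cc2O[C@@H]1c1ccc(OCc2ccccc2)c(OCc2ccccc2)c1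
A10 | alternative 3 | (2R)-2-{(R)-[3,4-bis(benzyloxy)phenyl][3,5-bis(benzyloxy)phenoxy]methyl}oxirane | C1O[C@H]1[C@H](Oc1cc(OCc2ccccc2)cc(OCc2ccccc2)c1)c1ccc(OCc2ccccc2)c(OCc2ccccc2)c1
A11 | alternative 3 | 3,5-bis(benzyloxy)phenol | Oc1cc(OCc2ccccc2)cc(OCc2ccccc2)c1
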